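The benzo ring of the 2,3-dihydrobenzofuran is built last. That ring (C3a–C4–C5–C6–C7–C7a) is substituted only at C7a (O1), C3a (C3) and C5 (the chain para to O1), which is the pattern of a 3-alkoxy-6-acylpyridazine joined to a terminal alkyne. Heating an anti-configured homopropargylic 6-(methoxycarbonyl)pyridazin-3-yl ether, whose C2 and C3 stereocentres are already set by acyclic chirality transfer, should trigger an intramolecular inverse-demand [4+2] cycloaddition and loss of N2. This forms C3a–C7a and C4–C5 and closes the dihydrofuran and benzene rings in one operation. A TIPS ether masks the C3 hydroxymethyl group throughout; the C5 ester is then homologated to the (E)-allylic alcohol.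

Key step: step 6

Assumption: the lipase in step 2 is taken to show the usual secondary-alcohol preference (CH2OSi large, ethynyl small), so that the (R)-acetate is the one hydrolysed (configuration of 4 to be checked as its Mosher ester), and 2-(triisopropylsilyloxy)acetaldehyde is taken as a catalogue aldehyde.

Step 1
Reactants: 1 2-[(triisopropylsilyl)oxy]acetaldehyde
Product: 3 rac-1-[(triisopropylsilyl)oxy]but-3-yn-2-yl acetate, via bromomagnesium alkoxide 2 (not isolated)
Conditions: HC≡CMgBr (1.1 equiv), THF, −78 → 0 °C; then Ac2O (1.5 equiv), DMAP (cat.), 0 °C → rt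
Reagents that add atoms: ethynylmagnesium bromide C#C[Mg]Br; acetic anhydride CC(=O)OC(C)=O
Why: Grignard 1,2-addition of the acetylide to the unhindered aldehyde, followed by acylation of the magnesium alkoxide in the same flask, should give the racemic propargylic acetate, whose new stereocentre is formed without control and is resolved in step 2.

Step 2
Reactants: 3 rac-1-[(triisopropylsilyl)oxy]but-3-yn-2-yl acetate
Product: 4 (2R)-1-[(triisopropylsilyl)oxy]but-3-yn-2-ol
Conditions: Burkholderia cepacia lipase (Amano PS), phosphate buffer pH 7/acetone 9:1, 30 °C, stopped near 45% conversion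
Reagents that add atoms: none
Why: Lipase-catalysed enantioselective ester hydrolysis (kinetic resolution) should release the (R)-alcohol, because with CH2OTIPS as the large and ethynyl as the small substituent the (R)-acetate is the matched enantiomer, while the (S)-acetate stays esterified and is removed by chromatography.

Step 3
Reactants: 4 (2R)-1-[(triisopropylsilyl)oxy]but-3-yn-2-ol
Product: 5 (2R)-1-[(triisopropylsilyl)oxy]but-3-yn-2-yl methanesulfonate
Conditions: MsCl (1.3 equiv), Et3N (2 equiv), CH2Cl2, −78 → −20 °C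
Reagents that add atoms: methanesulfonyl chloride CS(=O)(=O)Cl
Why: Mesylation takes place at oxygen and leaves the C–O bond intact, so the R configuration is retained in the activated propargylic ester.

Step 4
Reactants: 5 (2R)-1-[(triisopropylsilyl)oxy]but-3-yn-2-yl methanesulfonate; 6 3,4,5-trimethoxybenzaldehyde
Product: 8 (1R,2S)-2-{[(triisopropylsilyl)oxy]methyl}-1-(3,4,5-trimethoxyphenyl)but-3-yn-1-ol, via allenylzinc reagent 7 (not isolated)
Conditions: Pd(OAc)2 (5 mol%), PPh3 (5 mol%), Et2Zn (3 equiv), THF, −78 → −20 °C; aq. NH4Cl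
Reagents that add atoms: none
Why: Marshall propargylation, in which Pd(0) attacks the alkyne terminus anti to the mesylate (SN2′), transmetalation with Et2Zn gives the (M)-allenylzinc 7, and its syn-SE2′ addition to the aldehyde through a cyclic six-membered transition state transfers the axial chirality to C2 (S) while the aryl group turns away from the CH2OTIPS substituent, which sets C1 (R) in the anti relationship.

Step 5
Reactants: 8 (1R,2S)-2-{[(triisopropylsilyl)oxy]methyl}-1-(3,4,5-trimethoxyphenyl)but-3-yn-1-ol; 9 methyl 6-chloropyridazine-3-carboxylate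
Product: 11 methyl 6-{[(1R,2S)-2-{[(triisopropylsilyl)oxy]methyl}-1-(3,4,5-trimethoxyphenyl)but-3-yn-1-yl]oxy}pyridazine-3-carboxylate, via sodium alkoxide 10 (not isolated)
Conditions: NaH (1.05 equiv), THF, 0 °C, 20 min; then 9 (1.2 equiv), 0 °C → rt
Reagents that add atoms: none
Why: Nucleophilic aromatic substitution (addition–elimination) at C6 of the chlorodiazine, activated by the adjacent ring nitrogen and the para ester, forms the aryl–O bond without touching the carbinol C–O bond, so C1 stays R, and the bulky TIPS group is not expected to shift to the neighbouring alkoxide.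

Step 6
Reactants: 11 methyl 6-{[(1R,2S)-2-{[(triisopropylsilyl)oxy]methyl}-1-(3,4,5-trimethoxyphenyl)but-3-yn-1-yl]oxy}pyridazine-3-carboxylate
Product: 13 methyl (2R,3S)-3-{[(triisopropylsilyl)oxy]methyl}-2-(3,4,5-trimethoxyphenyl)-2,3-dihydro-1-benzofuran-5-carboxylate, via diazabicyclooctatriene adduct 12 (not isolated)
Conditions: 1,2-dichlorobenzene (0.02 M, degassed), 2,6-di-tert-butyl-4-methylpyridine (10 mol%), 160 °C, sealed tube
Reagents that add atoms: none
Why: The ester-substituted 1,2-diazine, a low-LUMO azadiene, takes up the tethered terminal alkyne across its C3 and C6 in an intramolecular inverse-electron-demand Diels–Alder reaction, and the 2,3-diazabicyclo[2.2.2]octatriene 12 expels N2 by retro-Diels–Alder reaction, so the arene appears without an oxidant. The closest known reaction type is the thermal conversion of 3-(but-3-ynyloxy)pyridazines into 2,3-dihydrobenzofurans. The dihydrofuran ring (O1–C2–C3–C3a–C7a) closes because the three-atom O–C–C tether lets only the internal alkyne carbon reach the oxygen-bearing diazine carbon (bond C3a–C7a), and the benzene ring closes by the same cycloaddition (bonds C3a–C7a and C4–C5) completed by loss of the N=N bridge. No stereocentre is created: C2 (R) and C3 (S) lie outside the reacting π-systems and are carried over from 11, and both facial approaches of the alkyne converge on 13 once the bridgeheads of 12 become sp2. The step needs rate selectivity (cyclisation before ionisation or elimination of the secondary benzylic heteroaryl ether) and regioselectivity (ester at C5, H at C4); the ester acceptor and the two trans-disposed tether substituents, which favour the folded rotamer, lower the barrier, the tether length fixes the orientation, and the dilute, apolar, base-buffered medium disfavours heterolysis.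

Step 7
Reactants: 13 methyl (2R,3S)-3-{[(triisopropylsilyl)oxy]methyl}-2-(3,4,5-trimethoxyphenyl)-2,3-dihydro-1-benzofuran-5-carboxylate
Product: 14 [(2R,3S)-3-{[(triisopropylsilyl)oxy]methyl}-2-(3,4,5-trimethoxyphenyl)-2,3-dihydro-1-benzofuran-5-yl]methanol
Conditions: DIBAL-H (2.5 equiv), CH2Cl2, −78 → 0 °C; aq. Rochelle salt
Reagents that add atoms: none
Why: DIBAL-H reduction of the aryl ester proceeds through the aldehyde to the benzylic alcohol under conditions that leave the silyl ether, the aryl methyl ethers and the cyclic benzylic ether untouched.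

Step 8
Reactants: 14 [(2R,3S)-3-{[(triisopropylsilyl)oxy]methyl}-2-(3,4,5-trimethoxyphenyl)-2,3-dihydro-1-benzofuran-5-yl]methanol
Product: 16 ethyl (2E)-3-[(2R,3S)-3-{[(triisopropylsilyl)oxy]methyl}-2-(3,4,5-trimethoxyphenyl)-2,3-dihydro-1-benzofuran-5-yl]prop-2-enoate, via benzofurancarbaldehyde 15 (not isolated)
Conditions: activated MnO2 (10 equiv), Ph3P=CHCO2Et (1.3 equiv), CH2Cl2, rt → 40 °C
Reagents that add atoms: ethyl (triphenylphosphoranylidene)acetate CCOC(=O)C=P(c1ccccc1)(c1ccccc1)c1ccccc1
Why: Tandem oxidation–Wittig olefination, in which MnO2 oxidises only the benzylic alcohol and the stabilised ylide traps aldehyde 15 as it forms, should give the (E)-enoate as expected for a stabilised ylide.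

Step 9
Reactants: 16 ethyl (2E)-3-[(2R,3S)-3-{[(triisopropylsilyl)oxy]methyl}-2-(3,4,5-trimethoxyphenyl)-2,3-dihydro-1-benzofuran-5-yl]prop-2-enoate
Product: 17 (2E)-3-[(2R,3S)-3-{[(triisopropylsilyl)oxy]methyl}-2-(3,4,5-trimethoxyphenyl)-2,3-dihydro-1-benzofuran-5-yl]prop-2-en-1-ol
Conditions: DIBAL-H (2.5 equiv), CH2Cl2, −78 °C; aq. Rochelle salt
Reagents that add atoms: none
Why: 1,2-Reduction of the α,β-unsaturated ester by DIBAL-H at −78 °C should give the allylic alcohol with the E double bond and both ring stereocentres unchanged.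

Step 10
Reactants: 17 (2E)-3-[(2R,3S)-3-{[(triisopropylsilyl)oxy]methyl}-2-(3,4,5-trimethoxyphenyl)-2,3-dihydro-1-benzofuran-5-yl]prop-2-en-1-ol
Product: 18 (2E)-3-[(2R,3S)-3-(hydroxymethyl)-2-(3,4,5-trimethoxyphenyl)-2,3-dihydro-1-benzofuran-5-yl]prop-2-en-1-ol
Conditions: TBAF (1.5 equiv), THF, 0 °C → rt; aq. NH4Cl
Reagents that add atoms: none
Why: Fluoride-induced desilylation, driven by formation of the Si–F bond, should free the primary alcohol under conditions to which the allylic alcohol, the alkene and the dihydrobenzofuran are inert.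

Compound list
1 | 2-[(triisopropylsilyl)oxy]acetaldehyde | CC(C)[Si](OCC=O)(C(C)C)C(C)C | starting material
2 | bromomagnesium 1-[(triisopropylsilyl)oxy]but-3-yn-2-olate (racemic, formed in the flask) | C#CC(O[Mg]Br)CO[Si](C(C)C)(C(C)C)C(C)C | intermediate
3 | rac-1-[(triisopropylsilyl)oxy]but-3-yn-2-yl acetate | C#CC(OC(C)=O)CO[Si](C(C)C)(C(C)C)C(C)C | intermediate
4 | (2R)-1-[(triisopropylsilyl)oxy]but-3-yn-2-ol | C#C[C@@H](O)CO[Si](C(C)C)(C(C)C)C(C)C | intermediate
5 | (2R)-1-[(triisopropylsilyl)oxy]but-3-yn-2-yl methanesulfonate | C#C[C@@H](OS(C)(=O)=O)CO[Si](C(C)C)(C(C)C)C(C)C | intermediate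
6 | 3,4,5-trimethoxybenzaldehyde | COc1cc(C=O)cc(OC)c1OC | starting material
7 | ethyl[(M)-4-(triisopropylsilyloxy)buta-1,2-dien-1-yl]zinc (formed in the flask; the M axial configuration is not encoded in the SMILES) | CC[Zn]C=C=CCO[Si](C(C)C)(C(C)C)C(C)C | intermediate
8 | (1R,2S)-2-{[(triisopropylsilyl)oxy]methyl}-1-(3,4,5-trimethoxyphenyl)but-3-yn-1-ol (anti) | COc1cc([C@H](O)[C@H](CO[Si](C(C)C)(C(C)C)C(C)C)C#C)cc(OC)c1OC | intermediate
9 | methyl 6-chloropyridazine-3-carboxylate | COC(=O)c1ccc(Cl)nn1 | starting material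
10 | sodium (1R,2S)-2-{[(triisopropylsilyl)oxy]methyl}-1-(3,4,5-trimethoxyphenyl)but-3-yn-1-olate (formed in the flask) | COc1cc([C@H]([O-])[C@H](CO[Si](C(C)C)(C(C)C)C(C)C)C#C)cc(OC)c1OC.[Na+] | intermediate
11 | methyl 6-{[(1R,2S)-2-{[(triisopropylsilyl)oxy]methyl}-1-(3,4,5-trimethoxyphenyl)but-3-yn-1-yl]oxy}pyridazine-3-carboxylate (anti ether) | COc1cc([C@H](Oc2ccc(C(=O)OC)nn2)[C@H](CO[Si](C(C)C)(C(C)C)C(C)C)C#C)cc(OC)c1OC | intermediate
12 | [4+2] adduct of 11: dihydrofuran-fused 2,3-diazabicyclo[2.2.2]octa-2,5,7-triene with the ester at one bridgehead and O1 at the other (bridgehead configuration not fixed, both forms converge; formed in the flask) | COC(=O)C12C=CC3(N=N1)O[C@@H](c4cc(OC)c(OC)c(OC)c4)[C@H](CO[Si](C(C)C)(C(C)C)C(C)C)C3=C2 | intermediate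
13 | methyl (2R,3S)-3-{[(triisopropylsilyl)oxy]methyl}-2-(3,4,5-trimethoxyphenyl)-2,3-dihydro-1-benzofuran-5-carboxylate (trans) | COc1cc([C@@H]2Oc3ccc(C(=O)OC)cc3[C@H]2CO[Si](C(C)C)(C(C)C)C(C)C)cc(OC)c1OC | intermediate
14 | [(2R,3S)-3-{[(triisopropylsilyl)oxy]methyl}-2-(3,4,5-trimethoxyphenyl)-2,3-dihydro-1-benzofuran-5-yl]methanol | COc1cc([C@@H]2Oc3ccc(CO)cc3[C@H]2CO[Si](C(C)C)(C(C)C)C(C)C)cc(OC)c1OC | intermediate
15 | (2R,3S)-3-{[(triisopropylsilyl)oxy]methyl}-2-(3,4,5-trimethoxyphenyl)-2,3-dihydro-1-benzofuran-5-carbaldehyde (formed in the flask) | COc1cc([C@@H]2Oc3ccc(C=O)cc3[C@H]2CO[Si](C(C)C)(C(C)C)C(C)C)cc(OC)c1OC | intermediate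
16 | ethyl (2E)-3-[(2R,3S)-3-{[(triisopropylsilyl)oxy]methyl}-2-(3,4,5-trimethoxyphenyl)-2,3-dihydro-1-benzofuran-5-yl]prop-2-enoate | COc1cc([C@@H]2Oc3ccc(/C=C/C(=O)OCC)cc3[C@H]2CO[Si](C(C)C)(C(C)C)C(C)C)cc(OC)c1OC | intermediate
17 | (2E)-3-[(2R,3S)-3-{[(triisopropylsilyl)oxy]methyl}-2-(3,4,5-trimethoxyphenyl)-2,3-dihydro-1-benzofuran-5-yl]prop-2-en-1-ol | COc1cc([C@@H]2Oc3ccc(/C=C/CO)cc3[C@H]2CO[Si](C(C)C)(C(C)C)C(C)C)cc(OC)c1OC | intermediate
18 | (2E)-3-[(2R,3S)-3-(hydroxymethyl)-2-(3,4,5-trimethoxyphenyl)-2,3-dihydro-1-benzofuran-5-yl]prop-2-en-1-ol (CNP0077408.1) | COc1cc([C@@H]2Oc3ccc(/C=C/CO)cc3[C@H]2CO)cc(OC)c1OC | target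

Total step count: 10. Longest linear sequence: 10 steps (1 → 18); 6 and 9 enter as purchased materials.

Steps most likely to fail

Step 6. The secondary benzylic C–O bond may break (heterolysis with O→N benzyl shift, or syn-elimination of the pyridazinone across C2–C3) below the temperature the [4+2] event needs, so the ether would be consumed before it cyclises. The fallback sets out from 8 and comes back at 15; it changes the diene and the exit from the key step. Alcohol 8 is etherified (NaH, THF, 0 °C) with 6-chloropyridazine-3-carbonitrile to give 6-{[(1R,2S)-2-{[(triisopropylsilyl)oxy]methyl}-1-(3,4,5-trimethoxyphenyl)but-3-yn-1-yl]oxy}pyridazine-3-carbonitrile F1. The nitrile is a stronger and sterically smaller acceptor at the bond-forming diazine carbon than the ester, so cycloaddition and N2 loss are expected to set in at a lower temperature (1,2-dichlorobenzene, raised stepwise from 110 °C) and to give (2R,3S)-3-{[(triisopropylsilyl)oxy]methyl}-2-(3,4,5-trimethoxyphenyl)-2,3-dihydro-1-benzofuran-5-carbonitrile F2. DIBAL-H (1.2 equiv, toluene, −78 °C, then aqueous hydrolysis of the aldimine) converts F2 into aldehyde 15, which is olefinated with Ph3P=CHCO2Et to 16.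

Step 4. The anti preference may erode with an aromatic aldehyde (a looser cyclic transition state), and the silyloxy group may be lost by β-elimination from the propargylic zinc tautomer of 7. The fallback sets out from 4 and comes back at 8; it replaces the zinc reagent made in the flask by an isolable boron reagent. Alcohol 4 is converted (ClCO2Me, pyridine, CH2Cl2) into (2R)-methyl 1-[(triisopropylsilyl)oxy]but-3-yn-2-yl carbonate F3. Copper(I)-catalysed borylation with B2pin2 (CuCl, Xantphos, NaOt-Bu, THF, rt) proceeds by borylcupration and anti β-oxygen elimination to give (M)-4,4,5,5-tetramethyl-2-[4-(triisopropylsilyloxy)buta-1,2-dien-1-yl]-1,3,2-dioxaborolane F4, which cannot tautomerise to a β-silyloxy propargyl metal. Thermal allenylboration of 6 (toluene, 60 °C) through the closed six-membered transition state, followed by aqueous cleavage of the borate, should return 8 with the same sense of chirality transfer.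

Step 5. The hindered alkoxide may attack the ester carbonyl of 9 instead of C6 (the released methoxide then consumes 9), or the base may induce loss of the newly formed pyridazinyloxy group. The fallback sets out from 8 and comes back at 11. The substitution is run on 6-chloropyridazine-3-carboxylic acid as its sodium carboxylate (NaH 2.2 equiv, DMF, 0 → 40 °C), which offers no electrophilic acyl group, to give 6-{[(1R,2S)-2-{[(triisopropylsilyl)oxy]methyl}-1-(3,4,5-trimethoxyphenyl)but-3-yn-1-yl]oxy}pyridazine-3-carboxylic acid F5. O-Methylation with TMSCHN2 (toluene/MeOH, 0 °C) then gives 11.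

Further compounds
F1 | step 6 | 6-{[(1R,2S)-2-{[(triisopropylsilyl)oxy]methyl}-1-(3,4,5-trimethoxyphenyl)but-3-yn-1-yl]oxy}pyridazine-3-carbonitrile | COc1cc([C@H](Oc2ccc(C#N)nn2)[C@H](CO[Si](C(C)C)(C(C)C)C(C)C)C#C)cc(OC)c1OC
F2 | step 6 | (2R,3S)-3-{[(triisopropylsilyl)oxy]methyl}-2-(3,4,5-trimethoxyphenyl)-2,3-dihydro-1-benzofuran-5-carbonitrile | COc1cc([C@@H]2Oc3ccc(C#N)cc3[C@H]2CO[Si](C(C)C)(C(C)C)C(C)C)cc(OC)c1OC
F3 | step 4 | (2R)-methyl 1-[(triisopropylsilyl)oxy]but-3-yn-2-yl carbonate | C#C[C@@H](OC(=O)OC)CO[Si](C(C)C)(C(C)C)C(C)C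
F4 | step 4 | (M)-4,4,5,5-tetramethyl-2-[4-(triisopropylsilyloxy)buta-1,2-dien-1-yl]-1,3,2-dioxaborolane (axial configuration not encoded in the SMILES) | CC1(C)OB(C=C=CCO[Si](C(C)C)(C(C)C)C(C)C)OC1(C)C
F5 | step 5 | 6-{[(1R,2S)-2-{[(triisopropylsilyl)oxy]methyl}-1-(3,4,5-trimethoxyphenyl)but-3-yn-1-yl]oxy}pyridazine-3-carboxylic acid | COc1cc([C@H](Oc2ccc(C(=O)O)nn2)[C@H](CO[Si](C(C)C)(C(C)C)C(C)C)C#C)cc(OC)c1OC
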